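**Retrosynthetic overview** (rings: A = 2,4,6-trihydroxyphenyl end, then B, C, D, E = 3,4,5-trihydroxyphenyl end)
1. Target 40 ⇐ global hydrogenolysis of the dodeca-O-benzyl pentamer phenol 39.
2. D–O–E, C–O–D and B–O–C ethers ⇐ iterative SNAr of hindered phenoxides on fluorobenzaldehydes (23, 33, 23), each followed by Baeyer–Villiger oxidation and formate cleavage to unmask the next phenol.
3. Ring A, and with it the most crowded A–O–B ether, ⇐ de novo: ring-closing Claisen aromatisation of diketo ester 14, made by the key intermolecular Claisen condensation of aryloxyacetate 10 with the dianion of methyl acetoacetate.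
4. Aryloxyacetate 10 ⇐ 2,4,6-trihydroxybenzaldehyde (ring B) by benzylation, O-alkylation, Baeyer–Villiger oxidation and MOM protection.
5. Ring order: B (bought arene) → A (built by two Claisen condensations) → C → D → E (fluoroarene building blocks appended).

Assumption: the target has no stereocentres and its diaryl ether axes rotate freely, so it is achiral and no stereocontrol is needed.

**Route**

Step 1
Reactants: 1 2,4,6-trihydroxybenzaldehyde; 2 benzyl bromide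
Product: 3 2,4-bis(benzyloxy)-6-hydroxybenzaldehyde
Conditions: BnBr (2.1 equiv), K2CO3 (2.2 equiv), DMF, 0 °C → rt
Reagents that add atoms: benzyl bromide, BrCc1ccccc1
Why: Williamson O-benzylation stops at the dibenzyl ether because the last ortho-OH is held in a strong hydrogen bond to the formyl group, which also deactivates the ring towards C-benzylation.

Step 2
Reactants: 3 2,4-bis(benzyloxy)-6-hydroxybenzaldehyde; 4 methyl bromoacetate
Product: 5 methyl 2-[3,5-bis(benzyloxy)-2-formylphenoxy]acetate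
Conditions: BrCH2CO2Me (1.2 equiv), K2CO3 (1.5 equiv), DMF, rt
Reagents that add atoms: methyl bromoacetate, COC(=O)CBr
Why: Williamson alkylation of the phenoxide with a reactive α-halo ester is fast at room temperature, where aldol closure to a benzofuran does not yet occur.

Step 3
Reactants: 5 methyl 2-[3,5-bis(benzyloxy)-2-formylphenoxy]acetate; 6 3-chloroperoxybenzoic acid
Product: 8 methyl 2-[3,5-bis(benzyloxy)-2-hydroxyphenoxy]acetate, via aryl formate 7 (not isolated)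
Conditions: mCPBA (1.2 equiv), CH2Cl2, 0 °C → rt; aq. Na2S2O3/NaHCO3 wash; then K2CO3 (0.2 equiv), MeOH, 0 °C; used promptly
Reagents that add atoms: 3-chloroperoxybenzoic acid, OOC(=O)c1cccc(Cl)c1
Why: Baeyer–Villiger oxidation of a 2,4,6-trialkoxybenzaldehyde proceeds with exclusive aryl migration, and the formate is methanolysed in methanol so that the methyl ester is unchanged and lactonisation is avoided.

Step 4
Reactants: 8 methyl 2-[3,5-bis(benzyloxy)-2-hydroxyphenoxy]acetate; 9 chloromethyl methyl ether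
Product: 10 methyl 2-[3,5-bis(benzyloxy)-2-(methoxymethoxy)phenoxy]acetate
Conditions: MOMCl (1.5 equiv), i-Pr2NEt (2 equiv), CH2Cl2, 0 °C → rt
Reagents that add atoms: chloromethyl methyl ether, COCCl
Why: O-alkylation gives a MOM acetal that is inert to the strong bases ahead and can later be removed without touching benzyl ethers.

Step 5
Reactants: 10 methyl 2-[3,5-bis(benzyloxy)-2-(methoxymethoxy)phenoxy]acetate; 11 methyl acetoacetate
Product: 14 methyl 6-[3,5-bis(benzyloxy)-2-(methoxymethoxy)phenoxy]-3,5-dioxohexanoate, via sodium enolate 12 (not isolated), via sodium lithium dianion 13 (not isolated)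
Conditions: 11 (3 equiv), NaH (3 equiv), THF, 0 °C; n-BuLi (3 equiv), 0 °C; then 10, −78 → 0 °C; cold 1 M HCl
Reagents that add atoms: methyl acetoacetate, COC(=O)CC(C)=O
Why: In this intermolecular Claisen condensation the γ-carbanion of the acetoacetate dianion acylates the α-aryloxy-activated methyl ester, and the β,δ-diketo ester formed is protected from further attack as its enolate.

Step 6
Reactants: 14 methyl 6-[3,5-bis(benzyloxy)-2-(methoxymethoxy)phenoxy]-3,5-dioxohexanoate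
Product: 15 2-[3,5-bis(benzyloxy)-2-(methoxymethoxy)phenoxy]benzene-1,3,5-triol
Conditions: t-BuOK (4 equiv), degassed THF (0.02 M), 0 → 65 °C, Ar; cold 1 M HCl
Reagents that add atoms: none
Why: The C6 carbanion, acidified by the aryloxy group, attacks the methyl ester in an intramolecular Claisen (Dieckmann-type) condensation, and irreversible tautomerisation of the cyclohexane-1,3,5-trione to the phloroglucinolate drives ring closure over reversible O-lactonisation.

Step 7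
Reactants: 15 2-[3,5-bis(benzyloxy)-2-(methoxymethoxy)phenoxy]benzene-1,3,5-triol; 16 acetic anhydride
Product: 17 2-[3,5-bis(benzyloxy)-2-(methoxymethoxy)phenoxy]benzene-1,3,5-triyl triacetate
Conditions: Ac2O (6 equiv), pyridine, DMAP (cat.), rt, Ar
Reagents that add atoms: acetic anhydride, CC(=O)OC(C)=O
Why: O-acylation converts the air-sensitive, C-nucleophilic phloroglucinol into a stable triacetate from which the phenoxides can be released one at a time.

Step 8
Reactants: 17 2-[3,5-bis(benzyloxy)-2-(methoxymethoxy)phenoxy]benzene-1,3,5-triyl triacetate; 18 benzyl chloride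
Product: 19 1,5-bis(benzyloxy)-2-(methoxymethoxy)-3-[2,4,6-tris(benzyloxy)phenoxy]benzene
Conditions: NaH (6.6 equiv), BnCl (3.6 equiv), DMF, H2O (3.3 equiv) added slowly, 0 °C → rt
Reagents that add atoms: benzyl chloride, ClCc1ccccc1
Why: Hydroxide formed in the flask cleaves the acetates gradually and each phenoxide is trapped at once by Williamson O-benzylation, which keeps the polyanion concentration low and suppresses C-benzylation.

Step 9
Reactants: 19 1,5-bis(benzyloxy)-2-(methoxymethoxy)-3-[2,4,6-tris(benzyloxy)phenoxy]benzene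
Product: 20 2,4-bis(benzyloxy)-6-[2,4,6-tris(benzyloxy)phenoxy]phenol
Conditions: conc. HCl (cat.), MeOH/THF (1:1), 45 °C
Reagents that add atoms: none
Why: Acid-catalysed acetal exchange removes the MOM group while benzyl and diaryl ethers are inert, and the large excess of methanol traps the methoxymethyl cation as dimethoxymethane before it can alkylate the electron-rich rings.

Step 10
Reactants: 21 4-fluoro-2,6-dimethoxybenzaldehyde
Product: 22 4-fluoro-2,6-dihydroxybenzaldehyde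
Conditions: BBr3 (3 equiv), CH2Cl2, −78 °C → rt; H2O
Reagents that add atoms: none
Why: Lewis-acid demethylation of aryl methyl ethers is assisted by chelation to the ortho formyl group and leaves the C–F bond intact.

Step 11
Reactants: 22 4-fluoro-2,6-dihydroxybenzaldehyde; 2 benzyl bromide
Product: 23 2,6-bis(benzyloxy)-4-fluorobenzaldehyde
Conditions: BnBr (2.4 equiv), K2CO3 (3 equiv), DMF, 50 °C
Reagents that add atoms: benzyl bromide, BrCc1ccccc1
Why: Williamson benzylation is much faster than SNAr of the phenoxides on the fluoride at this temperature, because the phenoxide-bearing rings are deactivated as electrophiles.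

Step 12
Reactants: 20 2,4-bis(benzyloxy)-6-[2,4,6-tris(benzyloxy)phenoxy]phenol; 23 2,6-bis(benzyloxy)-4-fluorobenzaldehyde
Product: 24 2,6-bis(benzyloxy)-4-{2,4-bis(benzyloxy)-6-[2,4,6-tris(benzyloxy)phenoxy]phenoxy}benzaldehyde
Conditions: 23 (1.3 equiv), Cs2CO3 (2 equiv), DMSO, 100 °C, Ar
Reagents that add atoms: 2,6-bis(benzyloxy)-4-fluorobenzaldehyde, O=Cc1c(OCc2ccccc2)cc(F)cc1OCc1ccccc1
Why: SNAr works because the fluoride is para to the formyl group and has two free ortho positions, so even the di-ortho-substituted caesium phenoxide can add.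

Step 13
Reactants: 24 2,6-bis(benzyloxy)-4-{2,4-bis(benzyloxy)-6-[2,4,6-tris(benzyloxy)phenoxy]phenoxy}benzaldehyde; 6 3-chloroperoxybenzoic acid
Product: 26 2,6-bis(benzyloxy)-4-{2,4-bis(benzyloxy)-6-[2,4,6-tris(benzyloxy)phenoxy]phenoxy}phenol, via aryl formate 25 (not isolated)
Conditions: mCPBA (1.2 equiv), CH2Cl2, 0 °C; aq. Na2S2O3/NaHCO3 wash; then K2CO3 (0.2 equiv), MeOH/THF, rt
Reagents that add atoms: 3-chloroperoxybenzoic acid, OOC(=O)c1cccc(Cl)c1
Why: Baeyer–Villiger oxidation with aryl migration is very fast for a 2,4,6-trioxygenated benzaldehyde, so a near-stoichiometric amount of peracid at 0 °C spares the other electron-rich rings.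

Step 14
Reactants: 27 5-fluoro-1,2,3-trimethoxybenzene; 28 N,N-dimethylformamide
Product: 31 6-fluoro-2,3,4-trimethoxybenzaldehyde, via aryllithium 29 (not isolated), via lithium hemiaminolate 30 (not isolated)
Conditions: n-BuLi (1.1 equiv), THF, −78 °C, 1 h; DMF (1.5 equiv), −78 → 0 °C; aq. HCl
Reagents that add atoms: N,N-dimethylformamide, CN(C)C=O
Why: Directed ortho-metalation can only occur at the two equivalent C–H positions flanked by F and OMe, so formylation gives a single regioisomer, and the lithiofluoroarene is stable to benzyne formation at −78 °C.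

Step 15
Reactants: 31 6-fluoro-2,3,4-trimethoxybenzaldehyde
Product: 32 6-fluoro-2,3,4-trihydroxybenzaldehyde
Conditions: BBr3 (4.5 equiv), CH2Cl2, −78 °C → rt; H2O
Reagents that add atoms: none
Why: BBr3 cleaves all three aryl methyl ethers by Lewis-acid-mediated demethylation without affecting the aryl fluoride.

Step 16
Reactants: 32 6-fluoro-2,3,4-trihydroxybenzaldehyde; 2 benzyl bromide
Product: 33 2,3,4-tris(benzyloxy)-6-fluorobenzaldehyde
Conditions: BnBr (3.6 equiv), K2CO3 (4 equiv), DMF, 50 °C, Ar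
Reagents that add atoms: benzyl bromide, BrCc1ccccc1
Why: Exhaustive Williamson benzylation under argon protects the oxidation-prone pyrogallol unit and gives the SNAr electrophile for ring D.

Step 17
Reactants: 26 2,6-bis(benzyloxy)-4-{2,4-bis(benzyloxy)-6-[2,4,6-tris(benzyloxy)phenoxy]phenoxy}phenol; 33 2,3,4-tris(benzyloxy)-6-fluorobenzaldehyde
Product: 34 2,3,4-tris(benzyloxy)-6-(2,6-bis(benzyloxy)-4-{2,4-bis(benzyloxy)-6-[2,4,6-tris(benzyloxy)phenoxy]phenoxy}phenoxy)benzaldehyde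
Conditions: 33 (1.5 equiv), Cs2CO3 (2 equiv), DMSO, 110 °C, Ar
Reagents that add atoms: 2,3,4-tris(benzyloxy)-6-fluorobenzaldehyde, O=Cc1c(F)cc(OCc2ccccc2)c(OCc2ccccc2)c1OCc1ccccc1
Why: SNAr is activated by the ortho formyl group, which stabilises the Meisenheimer adduct, and the other ortho position of the fluoride is unsubstituted.

Step 18
Reactants: 34 2,3,4-tris(benzyloxy)-6-(2,6-bis(benzyloxy)-4-{2,4-bis(benzyloxy)-6-[2,4,6-tris(benzyloxy)phenoxy]phenoxy}phenoxy)benzaldehyde; 6 3-chloroperoxybenzoic acid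
Product: 36 2,3,4-tris(benzyloxy)-6-(2,6-bis(benzyloxy)-4-{2,4-bis(benzyloxy)-6-[2,4,6-tris(benzyloxy)phenoxy]phenoxy}phenoxy)phenol, via aryl formate 35 (not isolated)
Conditions: mCPBA (1.2 equiv), CH2Cl2, 0 °C; aq. Na2S2O3/NaHCO3 wash; then K2CO3 (0.2 equiv), MeOH/THF, rt
Reagents that add atoms: 3-chloroperoxybenzoic acid, OOC(=O)c1cccc(Cl)c1
Why: Baeyer–Villiger oxidation with aryl migration is favoured by the two ortho and one para oxygen substituents and places the new phenol exactly where ring E must be attached.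

Step 19
Reactants: 36 2,3,4-tris(benzyloxy)-6-(2,6-bis(benzyloxy)-4-{2,4-bis(benzyloxy)-6-[2,4,6-tris(benzyloxy)phenoxy]phenoxy}phenoxy)phenol; 23 2,6-bis(benzyloxy)-4-fluorobenzaldehyde
Product: 37 2,6-bis(benzyloxy)-4-[2,3,4-tris(benzyloxy)-6-(2,6-bis(benzyloxy)-4-{2,4-bis(benzyloxy)-6-[2,4,6-tris(benzyloxy)phenoxy]phenoxy}phenoxy)phenoxy]benzaldehyde
Conditions: 23 (1.5 equiv), Cs2CO3 (2 equiv), DMSO, 100 °C, Ar
Reagents that add atoms: 2,6-bis(benzyloxy)-4-fluorobenzaldehyde, O=Cc1c(OCc2ccccc2)cc(F)cc1OCc1ccccc1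
Why: This is the same para-formyl-activated SNAr as in step 12, with the unhindered fluoride compensating for the crowded phenoxide.

Step 20
Reactants: 37 2,6-bis(benzyloxy)-4-[2,3,4-tris(benzyloxy)-6-(2,6-bis(benzyloxy)-4-{2,4-bis(benzyloxy)-6-[2,4,6-tris(benzyloxy)phenoxy]phenoxy}phenoxy)phenoxy]benzaldehyde; 6 3-chloroperoxybenzoic acid
Product: 39 2,6-bis(benzyloxy)-4-[2,3,4-tris(benzyloxy)-6-(2,6-bis(benzyloxy)-4-{2,4-bis(benzyloxy)-6-[2,4,6-tris(benzyloxy)phenoxy]phenoxy}phenoxy)phenoxy]phenol, via aryl formate 38 (not isolated)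
Conditions: mCPBA (1.2 equiv), CH2Cl2, 0 °C; aq. Na2S2O3/NaHCO3 wash; then K2CO3 (0.2 equiv), MeOH/THF, rt
Reagents that add atoms: 3-chloroperoxybenzoic acid, OOC(=O)c1cccc(Cl)c1
Why: Baeyer–Villiger oxidation with aryl migration installs the last oxygen, the 4-OH of ring E, which needs no protection before the final step.

Step 21
Reactants: 39 2,6-bis(benzyloxy)-4-[2,3,4-tris(benzyloxy)-6-(2,6-bis(benzyloxy)-4-{2,4-bis(benzyloxy)-6-[2,4,6-tris(benzyloxy)phenoxy]phenoxy}phenoxy)phenoxy]phenol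
Product: 40 5-{6-[2,6-dihydroxy-4-(2,4-dihydroxy-6-(2,4,6-trihydroxyphenoxy)phenoxy)phenoxy]-2,3,4-trihydroxyphenoxy}benzene-1,2,3-triol (target)
Conditions: H2 (1–3 bar), Pd(OH)2/C, degassed THF/MeOH (1:1), rt; filtration under Ar; Sephadex LH-20 (MeOH)
Reagents that add atoms: none
Why: Catalytic hydrogenolysis cleaves all twelve benzyl ethers under neutral conditions that leave diaryl ethers intact and spare the oxidation-prone polyphenol.

**Compound list**

1 | 2,4,6-trihydroxybenzaldehyde | O=Cc1c(O)cc(O)cc1O | starting material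
2 | benzyl bromide | BrCc1ccccc1 | starting material
3 | 2,4-bis(benzyloxy)-6-hydroxybenzaldehyde | O=Cc1c(O)cc(OCc2ccccc2)cc1OCc1ccccc1 | intermediate
4 | methyl bromoacetate | COC(=O)CBr | starting material
5 | methyl 2-[3,5-bis(benzyloxy)-2-formylphenoxy]acetate | COC(=O)COc1cc(OCc2ccccc2)cc(OCc2ccccc2)c1C=O | intermediate
6 | 3-chloroperoxybenzoic acid (mCPBA) | OOC(=O)c1cccc(Cl)c1 | starting material
7 | methyl 2-[3,5-bis(benzyloxy)-2-(formyloxy)phenoxy]acetate (aryl formate, not isolated) | COC(=O)COc1cc(OCc2ccccc2)cc(OCc2ccccc2)c1OC=O | intermediate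
8 | methyl 2-[3,5-bis(benzyloxy)-2-hydroxyphenoxy]acetate | COC(=O)COc1cc(OCc2ccccc2)cc(OCc2ccccc2)c1O | intermediate
9 | chloromethyl methyl ether | COCCl | starting material
10 | methyl 2-[3,5-bis(benzyloxy)-2-(methoxymethoxy)phenoxy]acetate | COC(=O)COc1cc(OCc2ccccc2)cc(OCc2ccccc2)c1OCOC | intermediate
11 | methyl acetoacetate | COC(=O)CC(C)=O | starting material
12 | sodium enolate of methyl acetoacetate (not isolated) | [Na+].COC(=O)C=C(C)[O-] | intermediate
13 | sodium lithium dianion of methyl acetoacetate (not isolated) | [Na+].[Li+].COC([O-])=CC([O-])=C | intermediate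
14 | methyl 6-[3,5-bis(benzyloxy)-2-(methoxymethoxy)phenoxy]-3,5-dioxohexanoate | COC(=O)CC(=O)CC(=O)COc1cc(OCc2ccccc2)cc(OCc2ccccc2)c1OCOC | intermediate
15 | 2-[3,5-bis(benzyloxy)-2-(methoxymethoxy)phenoxy]benzene-1,3,5-triol | COCOc1c(Oc2c(O)cc(O)cc2O)cc(OCc2ccccc2)cc1OCc1ccccc1 | intermediate
16 | acetic anhydride | CC(=O)OC(C)=O | starting material
17 | 2-[3,5-bis(benzyloxy)-2-(methoxymethoxy)phenoxy]benzene-1,3,5-triyl triacetate | COCOc1c(Oc2c(OC(C)=O)cc(OC(C)=O)cc2OC(C)=O)cc(OCc2ccccc2)cc1OCc1ccccc1 | intermediate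
18 | benzyl chloride | ClCc1ccccc1 | starting material
19 | 1,5-bis(benzyloxy)-2-(methoxymethoxy)-3-[2,4,6-tris(benzyloxy)phenoxy]benzene | COCOc1c(Oc2c(OCc3ccccc3)cc(OCc3ccccc3)cc2OCc2ccccc2)cc(OCc2ccccc2)cc1OCc1ccccc1 | intermediate
20 | 2,4-bis(benzyloxy)-6-[2,4,6-tris(benzyloxy)phenoxy]phenol (A–B phenol) | Oc1c(Oc2c(OCc3ccccc3)cc(OCc3ccccc3)cc2OCc2ccccc2)cc(OCc2ccccc2)cc1OCc1ccccc1 | intermediate
21 | 4-fluoro-2,6-dimethoxybenzaldehyde | COc1cc(F)cc(OC)c1C=O | starting material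
22 | 4-fluoro-2,6-dihydroxybenzaldehyde | O=Cc1c(O)cc(F)cc1O | intermediate
23 | 2,6-bis(benzyloxy)-4-fluorobenzaldehyde | O=Cc1c(OCc2ccccc2)cc(F)cc1OCc1ccccc1 | intermediate
24 | 2,6-bis(benzyloxy)-4-{2,4-bis(benzyloxy)-6-[2,4,6-tris(benzyloxy)phenoxy]phenoxy}benzaldehyde (A–B–C aldehyde) | O=Cc1c(OCc2ccccc2)cc(Oc2c(Oc3c(OCc4ccccc4)cc(OCc4ccccc4)cc3OCc3ccccc3)cc(OCc3ccccc3)cc2OCc2ccccc2)cc1OCc1ccccc1 | intermediate
25 | 2,6-bis(benzyloxy)-4-{2,4-bis(benzyloxy)-6-[2,4,6-tris(benzyloxy)phenoxy]phenoxy}phenyl formate (not isolated) | O=COc1c(OCc2ccccc2)cc(Oc2c(Oc3c(OCc4ccccc4)cc(OCc4ccccc4)cc3OCc3ccccc3)cc(OCc3ccccc3)cc2OCc2ccccc2)cc1OCc1ccccc1 | intermediate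
26 | 2,6-bis(benzyloxy)-4-{2,4-bis(benzyloxy)-6-[2,4,6-tris(benzyloxy)phenoxy]phenoxy}phenol (A–B–C phenol) | Oc1c(OCc2ccccc2)cc(Oc2c(Oc3c(OCc4ccccc4)cc(OCc4ccccc4)cc3OCc3ccccc3)cc(OCc3ccccc3)cc2OCc2ccccc2)cc1OCc1ccccc1 | intermediate
27 | 5-fluoro-1,2,3-trimethoxybenzene | COc1cc(F)cc(OC)c1OC | starting material
28 | N,N-dimethylformamide | CN(C)C=O | starting material
29 | (6-fluoro-2,3,4-trimethoxyphenyl)lithium (not isolated) | [Li]c1c(F)cc(OC)c(OC)c1OC | intermediate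
30 | lithium (dimethylamino)(6-fluoro-2,3,4-trimethoxyphenyl)methanolate (racemic, not isolated) | [Li+].[O-]C(N(C)C)c1c(F)cc(OC)c(OC)c1OC | intermediate
31 | 6-fluoro-2,3,4-trimethoxybenzaldehyde | O=Cc1c(F)cc(OC)c(OC)c1OC | intermediate
32 | 6-fluoro-2,3,4-trihydroxybenzaldehyde | O=Cc1c(F)cc(O)c(O)c1O | intermediate
33 | 2,3,4-tris(benzyloxy)-6-fluorobenzaldehyde | O=Cc1c(F)cc(OCc2ccccc2)c(OCc2ccccc2)c1OCc1ccccc1 | intermediate
34 | 2,3,4-tris(benzyloxy)-6-(2,6-bis(benzyloxy)-4-{2,4-bis(benzyloxy)-6-[2,4,6-tris(benzyloxy)phenoxy]phenoxy}phenoxy)benzaldehyde (A–B–C–D aldehyde) | O=Cc1c(Oc2c(OCc5ccccc5)cc(Oc3c(Oc4c(OCc5ccccc5)cc(OCc5ccccc5)cc4OCc4ccccc4)cc(OCc4ccccc4)cc3OCc3ccccc3)cc2OCc2ccccc2)cc(OCc2ccccc2)c(OCc2ccccc2)c1OCc1ccccc1 | intermediate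
35 | 2,3,4-tris(benzyloxy)-6-(2,6-bis(benzyloxy)-4-{2,4-bis(benzyloxy)-6-[2,4,6-tris(benzyloxy)phenoxy]phenoxy}phenoxy)phenyl formate (not isolated) | O=COc1c(Oc2c(OCc5ccccc5)cc(Oc3c(Oc4c(OCc5ccccc5)cc(OCc5ccccc5)cc4OCc4ccccc4)cc(OCc4ccccc4)cc3OCc3ccccc3)cc2OCc2ccccc2)cc(OCc2ccccc2)c(OCc2ccccc2)c1OCc1ccccc1 | intermediate
36 | 2,3,4-tris(benzyloxy)-6-(2,6-bis(benzyloxy)-4-{2,4-bis(benzyloxy)-6-[2,4,6-tris(benzyloxy)phenoxy]phenoxy}phenoxy)phenol (A–B–C–D phenol) | Oc1c(Oc2c(OCc5ccccc5)cc(Oc3c(Oc4c(OCc5ccccc5)cc(OCc5ccccc5)cc4OCc4ccccc4)cc(OCc4ccccc4)cc3OCc3ccccc3)cc2OCc2ccccc2)cc(OCc2ccccc2)c(OCc2ccccc2)c1OCc1ccccc1 | intermediate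
37 | 2,6-bis(benzyloxy)-4-[2,3,4-tris(benzyloxy)-6-(2,6-bis(benzyloxy)-4-{2,4-bis(benzyloxy)-6-[2,4,6-tris(benzyloxy)phenoxy]phenoxy}phenoxy)phenoxy]benzaldehyde (A–B–C–D–E aldehyde) | O=Cc1c(OCc6ccccc6)cc(Oc2c(Oc3c(OCc6ccccc6)cc(Oc4c(Oc5c(OCc6ccccc6)cc(OCc6ccccc6)cc5OCc5ccccc5)cc(OCc5ccccc5)cc4OCc4ccccc4)cc3OCc3ccccc3)cc(OCc3ccccc3)c(OCc3ccccc3)c2OCc2ccccc2)cc1OCc1ccccc1 | intermediate
38 | 2,6-bis(benzyloxy)-4-[2,3,4-tris(benzyloxy)-6-(2,6-bis(benzyloxy)-4-{2,4-bis(benzyloxy)-6-[2,4,6-tris(benzyloxy)phenoxy]phenoxy}phenoxy)phenoxy]phenyl formate (not isolated) | O=COc1c(OCc6ccccc6)cc(Oc2c(Oc3c(OCc6ccccc6)cc(Oc4c(Oc5c(OCc6ccccc6)cc(OCc6ccccc6)cc5OCc5ccccc5)cc(OCc5ccccc5)cc4OCc4ccccc4)cc3OCc3ccccc3)cc(OCc3ccccc3)c(OCc3ccccc3)c2OCc2ccccc2)cc1OCc1ccccc1 | intermediate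
39 | 2,6-bis(benzyloxy)-4-[2,3,4-tris(benzyloxy)-6-(2,6-bis(benzyloxy)-4-{2,4-bis(benzyloxy)-6-[2,4,6-tris(benzyloxy)phenoxy]phenoxy}phenoxy)phenoxy]phenol (A–B–C–D–E phenol) | Oc1c(OCc6ccccc6)cc(Oc2c(Oc3c(OCc6ccccc6)cc(Oc4c(Oc5c(OCc6ccccc6)cc(OCc6ccccc6)cc5OCc5ccccc5)cc(OCc5ccccc5)cc4OCc4ccccc4)cc3OCc3ccccc3)cc(OCc3ccccc3)c(OCc3ccccc3)c2OCc2ccccc2)cc1OCc1ccccc1 | intermediate
40 | 5-{6-[2,6-dihydroxy-4-(2,4-dihydroxy-6-(2,4,6-trihydroxyphenoxy)phenoxy)phenoxy]-2,3,4-trihydroxyphenoxy}benzene-1,2,3-triol (CNP0243665.0, achiral) | Oc1cc(O)c(Oc2cc(O)cc(O)c2Oc2cc(O)c(Oc3cc(O)c(O)c(O)c3Oc3cc(O)c(O)c(O)c3)c(O)c2)c(O)c1 | target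

**Totals**
Total step count: 21 (main line 1–9, 12, 13, 17–21; building block 23 in steps 10–11; building block 33 in steps 14–16).
Longest linear sequence: 16 steps (1 → 3 → 5 → 8 → 10 → 14 → 15 → 17 → 19 → 20 → 24 → 26 → 34 → 36 → 37 → 39 → 40).

**Steps most likely to fail, with fallbacks**

Step 6 (ring-closing Claisen to the phloroglucinol). The C6 carbanion is only singly activated, the ester can be masked as its enolate, and O-lactonisation to a 2-pyranone or retro-Claisen cleavage may compete. The fallback sets out from 3 and rejoins the route at 20, so steps 2–9 are skipped and the A–O–B ether is made by SNAr instead. The remaining phenol of 3 is benzylated (2, K2CO3, DMF, 60 °C) to 2,4,6-tris(benzyloxy)benzaldehyde F1. Oxidation with 6 gives 2,4,6-tris(benzyloxy)phenyl formate F2, and methanolysis gives 2,4,6-tris(benzyloxy)phenol F3. In parallel, purchased 2-fluoro-4,6-dimethoxybenzaldehyde F4 is demethylated with BBr3 to 2-fluoro-4,6-dihydroxybenzaldehyde F5 and benzylated with 2 to 2,4-bis(benzyloxy)-6-fluorobenzaldehyde F6. SNAr of F3 on F6 (Cs2CO3, DMSO, 100 °C) gives 2,4-bis(benzyloxy)-6-[2,4,6-tris(benzyloxy)phenoxy]benzaldehyde F7. Baeyer–Villiger oxidation with 6 then gives 2,4-bis(benzyloxy)-6-[2,4,6-tris(benzyloxy)phenoxy]phenyl formate F8, whose methanolysis delivers 20.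

Step 5 (dianion acylation). The dianion may simply deprotonate the α-aryloxy ester, giving recovered 10 or self-condensation. The fallback sets out from 10 and rejoins at 14, replacing ester acylation by aldol addition and oxidation. DIBAL-H (CH2Cl2, −78 °C) reduces 10 to 2-[3,5-bis(benzyloxy)-2-(methoxymethoxy)phenoxy]acetaldehyde F9. Aldol addition of dianion 13 (THF, −78 °C) gives racemic methyl 6-[3,5-bis(benzyloxy)-2-(methoxymethoxy)phenoxy]-5-hydroxy-3-oxohexanoate F10. Dess–Martin periodinane (CH2Cl2, rt) oxidises F10 to 14; the stereocentre of F10 is destroyed in this oxidation.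

Step 17 (SNAr on 33). The fluoride is deactivated by the para benzyloxy group and the nucleophile is a di-ortho-substituted phenoxide, so conversion may stall or the aldehyde may degrade at the temperature needed. The fallback sets out from 26 and rejoins at 34, replacing SNAr by copper-catalysed Ullmann coupling with the bromo analogue. Purchased 5-bromo-1,2,3-trimethoxybenzene F11 is formylated (Cl2CHOMe, TiCl4, CH2Cl2, 0 °C) to 6-bromo-2,3,4-trimethoxybenzaldehyde F12. BBr3 demethylation gives 6-bromo-2,3,4-trihydroxybenzaldehyde F13, and benzylation (2, K2CO3, DMF) gives 2,3,4-tris(benzyloxy)-6-bromobenzaldehyde F14. Coupling of 26 with F14 (CuI 10 mol %, N,N-dimethylglycine 30 mol %, Cs2CO3, dioxane, 100 °C), assisted by the ortho formyl group, gives 34.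

**Further compounds**
F1 | step 6 | 2,4,6-tris(benzyloxy)benzaldehyde | O=Cc1c(OCc2ccccc2)cc(OCc2ccccc2)cc1OCc1ccccc1
F2 | step 6 | 2,4,6-tris(benzyloxy)phenyl formate | O=COc1c(OCc2ccccc2)cc(OCc2ccccc2)cc1OCc1ccccc1
F3 | step 6 | 2,4,6-tris(benzyloxy)phenol | Oc1c(OCc2ccccc2)cc(OCc2ccccc2)cc1OCc1ccccc1
F4 | step 6 | 2-fluoro-4,6-dimethoxybenzaldehyde | COc1cc(OC)c(C=O)c(F)c1
F5 | step 6 | 2-fluoro-4,6-dihydroxybenzaldehyde | Oc1cc(O)c(C=O)c(F)c1
F6 | step 6 | 2,4-bis(benzyloxy)-6-fluorobenzaldehyde | O=Cc1c(F)cc(OCc2ccccc2)cc1OCc1ccccc1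
F7 | step 6 | 2,4-bis(benzyloxy)-6-[2,4,6-tris(benzyloxy)phenoxy]benzaldehyde | O=Cc1c(Oc2c(OCc3ccccc3)cc(OCc3ccccc3)cc2OCc2ccccc2)cc(OCc2ccccc2)cc1OCc1ccccc1
F8 | step 6 | 2,4-bis(benzyloxy)-6-[2,4,6-tris(benzyloxy)phenoxy]phenyl formate | O=COc1c(Oc2c(OCc3ccccc3)cc(OCc3ccccc3)cc2OCc2ccccc2)cc(OCc2ccccc2)cc1OCc1ccccc1
F9 | step 5 | 2-[3,5-bis(benzyloxy)-2-(methoxymethoxy)phenoxy]acetaldehyde | O=CCOc1cc(OCc2ccccc2)cc(OCc2ccccc2)c1OCOC
F10 | step 5 | methyl 6-[3,5-bis(benzyloxy)-2-(methoxymethoxy)phenoxy]-5-hydroxy-3-oxohexanoate (racemic) | COC(=O)CC(=O)CC(O)COc1cc(OCc2ccccc2)cc(OCc2ccccc2)c1OCOC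
F11 | step 17 | 5-bromo-1,2,3-trimethoxybenzene | COc1cc(Br)cc(OC)c1OC
F12 | step 17 | 6-bromo-2,3,4-trimethoxybenzaldehyde | O=Cc1c(Br)cc(OC)c(OC)c1OC
F13 | step 17 | 6-bromo-2,3,4-trihydroxybenzaldehyde | O=Cc1c(Br)cc(O)c(O)c1O
F14 | step 17 | 2,3,4-tris(benzyloxy)-6-bromobenzaldehyde | O=Cc1c(Br)cc(OCc2ccccc2)c(OCc2ccccc2)c1OCc1ccccc1
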